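The data are simulated from invented constants, and the scatter is random.

At early times a flask shows how fast target is made, and at late times how fast it goes again, so I meant to reckon the green yield at both ends and join them.

the same everywhere: coupling partner 0.480 M

| flask | starting material | catalyst | target | time |
|---|---|---|---|---|
| teal | 0.600 M | 0.00300 M |  |  |
| red | 0.600 M | 0.00300 M | 0.300 M |  |
| blue | 0.300 M | 0.00300 M |  |  |
| grey | 0.600 M | 0.00450 M |  |  |
| green | 0.170 M | 0.00300 M |  | 61 min |

- teal run (time / min: [target] / M): 2.7: 0.0395; 8.2: 0.1119; 16: 0.1845; 25: 0.2472; 36: 0.2868; 48: 0.3193; 61: 0.3363
- red run (time / min: [target] / M): 2.7: 0.3233; 8.2: 0.3714; 16: 0.4180; 25: 0.4579; 36: 0.4821; 48: 0.4998; 61: 0.5058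
- blue run (time / min: [target] / M): 2.7: 0.0291; 8.2: 0.0810; 16: 0.1375; 25: 0.1723; 36: 0.1984; 48: 0.2065; 61: 0.2107
- grey run (time / min: [target] / M): 2.7: 0.0653; 8.2: 0.1621; 16: 0.2559; 25: 0.3180; 36: 0.3561; 48: 0.3680; 61: 0.3751

(standard deviation of a reading: 0.002 M)

- order of the initial rate in [catalyst], near the charge of the teal run, the rate being that where two percent of its starting material are target
- order of the initial rate in [starting material], near the charge of the teal run, the rate being that where two percent of its starting material are target (one fixed amount of target, the same in the runs compared)
- target in the green run at 61 min, as a share of the starting material charged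

- Overall: starting material + coupling partner -> target, with catalyst as catalyst.
- Constant volume, constant temperature.
- Bound and free are read together.
- An order is taken over about fifteen percent of the charge, up and down.

Red began with 0.300 M more target than teal, yet by 8.2 min the red-minus-teal gap had shrunk to 0.260 M, so I read target as being lost. Treating that as a first-order decay gave a constant λ of 0.0177 min⁻¹. Between 48 min and 61 min the same gap decayed at only 0.00484 min⁻¹, slower than at the start, and since coupling partner falls as a flask runs, I guessed that the loss goes with it. I therefore carried the loss coefficient κ, the early λ per unit of charged coupling partner,: 0.0368 M⁻¹ min⁻¹.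

Let S and R be a flask's charges of starting material and coupling partner, and let m, the mean making time, be half of S divided by the early rate. Making target spends coupling partner one for one, so in green, whose R stands above its S, making alone leaves the partner near 0.395 M at m and at 0.310 M once the whole of S is made. I took this lower figure, R − S, as a round stand-in for the coupling partner after m, which serves only for flasks with R above S and so not for teal, red or grey, and I joined the ends thus:

share of S found as target at time t ≈ exp(−κ (R − S) (t − m))

I then asked which input mattered. The catalyst order did not enter, because green holds the same catalyst as blue; grey over teal at 8.2 min put that order at 0.914. Blue over teal gave a chord order in starting material of 0.466, and I would put the local order below that. Blue's early rate, 0.00988 M min⁻¹, gave green m = 8.60 min. With green's loss constant 0.0114 min⁻¹, doubling m raised the share by 5.7 percentage points. The scatter in κ, 0.00277 M⁻¹ min⁻¹, moved it by 2.5 points. Using R in place of R − S moved it by 15 points, the largest change. My number for green was 55.0%.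

The forecast, holding that “the catalyst is dying”, gave 1.32 for the catalyst order, 0.43 for the starting-material order and 78% for green.

The simulation gave orders of 1.0 and 0.33, and green stood at 55.9% at 61 min.

    catalyst + starting material → catalyst-substrate complex (29.34 M⁻¹ min⁻¹)
    catalyst-substrate complex + coupling partner → target + catalyst (22.98 M⁻¹ min⁻¹)
    target + coupling partner → side product (0.04362 M⁻¹ min⁻¹)
    catalyst + starting material ⇌ idle catalyst-substrate complex, settled at all times (1.010 M⁻¹)

Among these steps target meets coupling partner and becomes side product. In green, κ gives a time constant of 87.7 min over the 52.4 min after m. In blue, κ gives a loss constant of 0.00663 min⁻¹ and m is 15.2 min, so the rule gives 73.8%, and blue's reading at 61 min was 70.2% of its starting material.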